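Remark (assumption on the chemistry): lignan locants are used beside ring numbers. Guaiacyl half: C7 (carbinol), C8 (ring C-4), C9 (ring C-5). Catechol half: C7' (ring C-2), C8' (ring C-3), C9' (CH2OH). Compounds 1, 2 and 7 are taken as commercial.

## Analysis of the target

The target is a 2,3,4-trisubstituted oxolane (O1, C2 = C7', C3 = C8', C4 = C8, C5 = C9) that carries a catechol ring on C2, a hydroxymethyl group (C9') on C3 and an aryl carbinol (C7, guaiacyl) on C4. Four contiguous stereocentres are present: C7' (S), C8' (R), C8 (R) and the exocyclic C7 (R). The ring is 2,3-trans and 3,4-cis, the latter being the less stable arrangement, so any intermediate with an enolisable C8 or C8' in a monocyclic oxolane drifts to the wrong isomer. The two hydroxyl groups O–C7 and O–C9' sit on the cis arms of C8 and C8' and form a 1,4-diol: the chain O7–C7–C8–C8'–C9' is the ring-opened form of a γ-lactone cis-fused to the oxolane, and 7R corresponds to the guaiacyl group on the concave face of that bicycle. This is the feature the route exploits. The free para-hydroxybenzylic alcohol ionises under acid to a quinone methide that is trapped by the C9' hydroxyl (furofuran formation), the benzylic C–O bonds at C7 and C7' are open to hydrogenolysis, and the catechol is air-sensitive in base. The two aryl rings differ by one O-methyl group only and the two benzylic oxygens have nearly the same reactivity, so they must be told apart by construction, not by late selective reactions.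

## Retrosynthetic reasoning

Target 11 is traced back to its tribenzyl ether 10. Only three aryl O–benzyl bonds are cut, because benzyl ethers survive every earlier step and are removed under neutral conditions, which the acid-labile para-hydroxybenzylic carbinol requires.

In 10 a bond that the target does not contain is added in the retrosynthetic sense: the acyl bond between C9' and the oxygen on C7, which gives the cis-fused furofuranone 9. This temporary lactone ring forces C8 and C8' cis, stores the C7 configuration as "aryl on the concave face", and makes the two benzylic oxygens chemically different. The forward reaction is a hydride reduction of the lactone that cleaves only the acyl C–O bond.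

Lactone 9 is cut at the C7–C8 bond and at the lactone C–O bond, which leads to aldehyde 7 and the cyclic enoate 6. C7 is treated as a ketyl radical (umpolung of the aldehyde) and C8 as the β-carbon of an enoate whose carboxyl carbon is C9'. This is the 1,4-relationship C7–O/C9', not the 1,3-relationship C7–O/C9 of an aldol disconnection. One forward operation has to join the two aryl halves, close the lactone and set C7, C8 and C8' relative to the single stereocentre C7' of 6. The step is stereoconvergent at C8', because only the cis ester can lactonise and the trans ester can epimerise.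

Enoate 6 is cut at the ring double bond C8=C8' and goes back to diene 5. The forward ring-closing metathesis of an O-allylated α-methylene β-hydroxy ester is a reliable way to a 2,5-dihydrofuran-3-carboxylate and leaves C7' untouched.

Diene 5 is cut at the allyl–oxygen bond to give carbinol 4, which is the R enantiomer of racemic 3. Compound 3 is cut at C7'–C8' and comes from aldehyde 1 and acrylate 2 in a Morita–Baylis–Hillman reaction. The only stereocentre that needs an external source of chirality, C7', is fixed by an enzymatic resolution at this early and cheap stage.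

## Alternatives that were turned down

Alternative 1: the textbook disconnection cuts C7–C8 as an aldol bond and O–C7' as a benzylic etherification. The forward key step would be the aldol addition of a 4-substituted butyrolactone enolate to 7 to give adduct A1, followed by lactone reduction and acid-mediated closure of the C9 hydroxyl onto a C7' cation. It was turned down for three reasons. The lithium lactone enolate has a fixed geometry and little bias between open and closed transition states, so C7 would form with weak simple diastereoselection. After reduction, C7 and C7' are two para-alkoxybenzylic carbinols of almost equal ionisation tendency, so the acid that closes the oxolane also closes C7–O–C9' to the furofuran unless further protecting-group steps are added. And three separate stereo-defining operations on acyclic or monocyclic material make the route clearly longer.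

Alternative 2: the C8–C8' bond is cut and formed by a radical 5-exo cyclisation. Opening the epoxide of ether A2 with Cp2TiCl (trivalent titanium) would give a C8' radical that adds to the cinnamyl double bond. The chair-like transition state should deliver the 2,3-trans-3,4-cis ring, but the benzylic C7 radical that results is planar and is trapped without facial control. Oxygenation at C7 would therefore be unselective, and the known alternative of closing C7–O–C9' by displacement leads to the convex-face aryl isomer, whose ring cannot be reopened with retention at C7. The hardest stereocentre of this target would be left unsolved.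

Alternative 3: the C8'–C7' bond is cut and formed by an intramolecular carbenoid C–H insertion. Diazo lactone A3 with Rh2(OAc)4 would insert into the benzylic ether C–H bond and close the oxolane onto a preformed lactone. The five-membered insertion transition state places the aryl group of the ether away from the catalyst and hence on the concave face, which would give A4, the C7' epimer of what is needed. A correction by acid equilibration would also put the concave-face aryl group at C7 at risk. In addition A3 needs the less stable 4,5-cis lactone, made and diazotised in more steps than the whole route below.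

Key step: step 5

## Steps

Step 1
Reactants: 1 3,4-bis(benzyloxy)benzaldehyde; 2 methyl acrylate
Product: 3 methyl 2-{[3,4-bis(benzyloxy)phenyl](hydroxy)methyl}prop-2-enoate (racemic)
Conditions: DABCO (1 equiv), 2 (3 equiv), MeOH, rt, several days
Reagents that add atoms: none
Why: Morita–Baylis–Hillman reaction: DABCO adds to 2, the ammonium enolate adds to the aldehyde of 1 and elimination returns the amine; this joins C7' to C8' and installs the α-methylene ester that later becomes the ring enoate. The carbinol is formed racemic and the benzyl ethers are inert.

Step 2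
Reactants: 3 methyl 2-{[3,4-bis(benzyloxy)phenyl](hydroxy)methyl}prop-2-enoate (racemic)
Product: 4 methyl 2-{(R)-[3,4-bis(benzyloxy)phenyl](hydroxy)methyl}prop-2-enoate
Conditions: Burkholderia cepacia lipase (Amano PS, immobilised), vinyl acetate (3 equiv), t-BuOMe, 35 °C, run to just past half conversion; chromatography
Reagents that add atoms: none
Why: Lipase-catalysed kinetic resolution by irreversible transesterification: one enantiomer of the secondary carbinol is acetylated and the other is recovered. With the aryl group as the large substituent, the usual empirical rule for lipases predicts acylation of the S alcohol, which leaves R-configured 4 and so fixes C7'.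

Step 3
Reactants: 4 methyl 2-{(R)-[3,4-bis(benzyloxy)phenyl](hydroxy)methyl}prop-2-enoate
Product: 5 methyl 2-{(R)-[3,4-bis(benzyloxy)phenyl](prop-2-en-1-yloxy)methyl}prop-2-enoate
Conditions: allyl bromide (5 equiv), Ag2O (2 equiv), 4 Å molecular sieves, Et2O, rt, dark
Reagents that add atoms: allyl bromide, C=CCBr
Why: Silver-oxide-mediated Williamson-type O-allylation under nearly neutral conditions, chosen because a free alkoxide of 4 would invite retro-aldol-type cleavage and oxa-Michael side reactions. The C7'–O bond is not broken, so the configuration is retained.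

Step 4
Reactants: 5 methyl 2-{(R)-[3,4-bis(benzyloxy)phenyl](prop-2-en-1-yloxy)methyl}prop-2-enoate
Product: 6 methyl (2R)-2-[3,4-bis(benzyloxy)phenyl]-2,5-dihydrofuran-3-carboxylate
Conditions: second-generation Grubbs catalyst RuCl2(=CHPh)(H2IMes)(PCy3) (5 mol %), CH2Cl2 (0.01 M), 40 °C
Reagents that add atoms: none
Why: Ring-closing olefin metathesis between the allyl ether and the 1,1-disubstituted acrylate alkene, a closure well known for O-allylated Morita–Baylis–Hillman adducts. It forms the ring double bond C8=C8' with loss of ethene and does not touch C7'.

Step 5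
Reactants: 6 methyl (2R)-2-[3,4-bis(benzyloxy)phenyl]-2,5-dihydrofuran-3-carboxylate; 7 4-(benzyloxy)-3-methoxybenzaldehyde
Product: 9 (3R,3aR,6S,6aS)-3-[4-(benzyloxy)-3-methoxyphenyl]-6-[3,4-bis(benzyloxy)phenyl]tetrahydro-1H,3H-furo[3,4-c]furan-1-one, via hydroxy ester 8 (not isolated)
Conditions: SmI2 (0.1 M in THF, 5 equiv), t-BuOH (3 equiv), THF, −78 to −20 °C, 7 (2.5 equiv) added slowly by syringe pump; aq. NH4Cl; then KOt-Bu (0.2 equiv), THF, 0 °C
Reagents that add atoms: none
Why: SmI2 reduces aldehyde 7 to its samarium-bound ketyl radical, which adds to ring C-4 (C8) of enoate 6; a second electron transfer gives the samarium ester enolate, tert-butanol protonates it at C-3 (C8'), and the trivalent samarium alkoxide on C7 acylates the neighbouring ester to close the γ-lactone (5-exo-trig acyl substitution), the oxolane ring being already present. The closest known reaction type is the SmI2-mediated reductive coupling of aldehydes and ketones with acrylates and crotonates to γ-butyrolactones. C8: the ketyl adds to the ring face opposite the C-2 aryl group, which allylic strain with the coplanar ester pushes into a pseudo-axial, face-shielding position. C7: an open transition state with the bulky O–Sm group anti to C-3 and the ketyl aryl group next to H-4 and not next to C-5 gives, after bond rotation on ring closure, the β,γ-cis lactone with the guaiacyl group on the concave face; this is the sense such couplings favour with (E)-β-substituted enoates, and it is the 7R configuration. C8': only a cis ring fusion lets the lactone close, so the cis isomer of 8 lactonises directly and its C-3 epimer is funnelled into 9 through enolate equilibration with catalytic KOt-Bu (stereoconvergent). The step needs cross-coupling to outrun pinacol dimerisation of the aryl ketyl, which slow addition of 7 to SmI2 in the presence of 6 should secure; it also needs the ester enolate not to expel the ring oxygen from C7', which the poor overlap of the endocyclic C–O bond with the enolate and the low temperature should secure.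

Step 6
Reactants: 9 (3R,3aR,6S,6aS)-3-[4-(benzyloxy)-3-methoxyphenyl]-6-[3,4-bis(benzyloxy)phenyl]tetrahydro-1H,3H-furo[3,4-c]furan-1-one
Product: 10 [(2S,3R,4R)-2-[3,4-bis(benzyloxy)phenyl]-4-{(R)-[4-(benzyloxy)-3-methoxyphenyl](hydroxy)methyl}oxolan-3-yl]methanol
Conditions: LiAlH4 (2 equiv), THF, 0 °C; aqueous potassium sodium tartrate work-up; chromatography on base-washed silica
Reagents that add atoms: none
Why: Hydride reduction of the γ-lactone to the 1,4-diol cleaves the acyl C9'–O bond, the bond that is not in the target, and leaves the C7–O bond and all four stereocentres untouched. Aryl benzyl ethers and the oxolane are inert to LiAlH4, and the non-acidic work-up avoids ionisation of the benzylic carbinol.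

Step 7
Reactants: 10 [(2S,3R,4R)-2-[3,4-bis(benzyloxy)phenyl]-4-{(R)-[4-(benzyloxy)-3-methoxyphenyl](hydroxy)methyl}oxolan-3-yl]methanol
Product: 11 4-[(2S,3R,4R)-4-[(R)-hydroxy(4-hydroxy-3-methoxyphenyl)methyl]-3-(hydroxymethyl)oxolan-2-yl]benzene-1,2-diol
Conditions: H2 (1 atm), Pd/C (10 wt %), EtOAc–EtOH (1:1), rt, stopped after uptake of 3 equiv H2; filtration under argon
Reagents that add atoms: none
Why: Heterogeneous hydrogenolysis of the three aryl benzyl ethers, which under neutral conditions at 1 atm should be much faster than hydrogenolysis of the benzylic C7–OH and C7'–O bonds. The neutral medium avoids quinone-methide formation from the liberated para-hydroxybenzylic alcohol, and no stereocentre is affected.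

## Compound list

1 | 3,4-bis(benzyloxy)benzaldehyde | O=Cc1ccc(OCc2ccccc2)c(OCc2ccccc2)c1 | starting material
2 | methyl acrylate | C=CC(=O)OC | starting material
3 | methyl 2-{[3,4-bis(benzyloxy)phenyl](hydroxy)methyl}prop-2-enoate (racemic) | C=C(C(=O)OC)C(O)c1ccc(OCc2ccccc2)c(OCc2ccccc2)c1 | intermediate
4 | methyl 2-{(R)-[3,4-bis(benzyloxy)phenyl](hydroxy)methyl}prop-2-enoate | C=C(C(=O)OC)[C@H](O)c1ccc(OCc2ccccc2)c(OCc2ccccc2)c1 | intermediate
5 | methyl 2-{(R)-[3,4-bis(benzyloxy)phenyl](prop-2-en-1-yloxy)methyl}prop-2-enoate | C=CCO[C@@H](C(=C)C(=O)OC)c1ccc(OCc2ccccc2)c(OCc2ccccc2)c1 | intermediate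
6 | methyl (2R)-2-[3,4-bis(benzyloxy)phenyl]-2,5-dihydrofuran-3-carboxylate | COC(=O)C1=CCO[C@@H]1c1ccc(OCc2ccccc2)c(OCc2ccccc2)c1 | intermediate
7 | 4-(benzyloxy)-3-methoxybenzaldehyde | COc1cc(C=O)ccc1OCc1ccccc1 | starting material
8 | methyl (2S,4R)-2-[3,4-bis(benzyloxy)phenyl]-4-{(R)-[4-(benzyloxy)-3-methoxyphenyl](hydroxy)methyl}oxolane-3-carboxylate (both C-3 epimers, formed as the samarium alkoxide) | COc1cc([C@H](O)[C@H]2CO[C@H](c3ccc(OCc4ccccc4)c(OCc4ccccc4)c3)C2C(=O)OC)ccc1OCc1ccccc1 | intermediate
9 | (3R,3aR,6S,6aS)-3-[4-(benzyloxy)-3-methoxyphenyl]-6-[3,4-bis(benzyloxy)phenyl]tetrahydro-1H,3H-furo[3,4-c]furan-1-one | COc1cc([C@H](O3)[C@H]2CO[C@H](c4ccc(OCc5ccccc5)c(OCc5ccccc5)c4)[C@H]2C3=O)ccc1OCc1ccccc1 | intermediate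
10 | [(2S,3R,4R)-2-[3,4-bis(benzyloxy)phenyl]-4-{(R)-[4-(benzyloxy)-3-methoxyphenyl](hydroxy)methyl}oxolan-3-yl]methanol | COc1cc([C@H](O)[C@H]2CO[C@H](c3ccc(OCc4ccccc4)c(OCc4ccccc4)c3)[C@H]2CO)ccc1OCc1ccccc1 | intermediate
11 | 4-[(2S,3R,4R)-4-[(R)-hydroxy(4-hydroxy-3-methoxyphenyl)methyl]-3-(hydroxymethyl)oxolan-2-yl]benzene-1,2-diol | COc1cc([C@H](O)[C@H]2CO[C@H](c3ccc(O)c(O)c3)[C@H]2CO)ccc1O | target

## Step count and least certain steps

Total step count: 7. Longest linear sequence: 7 steps (1 → 3 → 4 → 5 → 6 → 9 → 10 → 11); aldehyde 7 enters at step 5.

Step 5 (key step). Three things are most likely to go wrong: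
- Pinacol dimerisation of the stabilised aryl ketyl may outrun its addition to a trisubstituted, fairly hindered enoate.
- A chelated transition state in place of the open one would erode or reverse the selectivity at C7.
- Facial control by the C-2 aryl group, which is one atom removed from the reacting carbon, may be incomplete.

Step 1. The amine-catalysed addition may stall, because the 3,4-dialkoxy-substituted aldehyde is a weak electrophile and the reaction is reversible. Fallback (sets out from 1, returns at 3): hydroalumination of methyl propiolate with i-Bu2AlH and N-methylmorpholine N-oxide in THF at 0 °C gives methyl 2-[bis(2-methylpropyl)alumanyl]prop-2-enoate F1, which adds to aldehyde 1 as a preformed vinyl nucleophile and gives 3 after aqueous work-up.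

Step 2. Slow acylation and low enantiomer discrimination are possible, because the carbinol is flanked by two large groups; the sense of the enzyme's preference is predicted, not known. Fallback (sets out from 3, returns at 4): 3 is converted with Boc2O and DMAP into methyl 2-{[3,4-bis(benzyloxy)phenyl][(tert-butoxycarbonyl)oxy]methyl}prop-2-enoate F2. A tertiary-amine-catalysed asymmetric allylic substitution with water, using whichever of (DHQD)2AQN or (DHQ)2AQN gives the R carbinol, in aqueous dioxane, converts both enantiomers of F2 into 4 by two successive SN2' displacements. This is a deracemisation and not a resolution.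

Step 7. Over-reduction by hydrogenolysis of the benzylic C7–OH bond may set in once the para-hydroxyl group is free, and ring-opening hydrogenolysis at C7' is also conceivable. Fallback (sets out from 10, returns at 11): both hydroxyl groups of 10 are silylated with TBSOTf and 2,6-lutidine in CH2Cl2 at −78 °C to give (2S,3R,4R)-2-[3,4-bis(benzyloxy)phenyl]-4-{(R)-[4-(benzyloxy)-3-methoxyphenyl][(tert-butyldimethylsilyl)oxy]methyl}-3-{[(tert-butyldimethylsilyl)oxy]methyl}oxolane F3, in which the bulky silyl ether should shield the benzylic C7–O bond. Hydrogenolysis (H2, Pd/C, EtOAc) gives 4-[(2S,3R,4R)-4-{(R)-[(tert-butyldimethylsilyl)oxy](4-hydroxy-3-methoxyphenyl)methyl}-3-{[(tert-butyldimethylsilyl)oxy]methyl}oxolan-2-yl]benzene-1,2-diol F4. Tetrabutylammonium fluoride buffered with acetic acid in THF under argon then releases 11.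

## Further compounds

F1 | step 1 | methyl 2-[bis(2-methylpropyl)alumanyl]prop-2-enoate | C=C(C(=O)OC)[Al](CC(C)C)CC(C)C
F2 | step 2 | methyl 2-{[3,4-bis(benzyloxy)phenyl][(tert-butoxycarbonyl)oxy]methyl}prop-2-enoate (racemic) | C=C(C(=O)OC)C(OC(=O)OC(C)(C)C)c1ccc(OCc2ccccc2)c(OCc2ccccc2)c1
F3 | step 7 | (2S,3R,4R)-2-[3,4-bis(benzyloxy)phenyl]-4-{(R)-[4-(benzyloxy)-3-methoxyphenyl][(tert-butyldimethylsilyl)oxy]methyl}-3-{[(tert-butyldimethylsilyl)oxy]methyl}oxolane | COc1cc([C@H](O[Si](C)(C)C(C)(C)C)[C@H]2CO[C@H](c3ccc(OCc4ccccc4)c(OCc4ccccc4)c3)[C@H]2CO[Si](C)(C)C(C)(C)C)ccc1OCc1ccccc1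
F4 | step 7 | 4-[(2S,3R,4R)-4-{(R)-[(tert-butyldimethylsilyl)oxy](4-hydroxy-3-methoxyphenyl)methyl}-3-{[(tert-butyldimethylsilyl)oxy]methyl}oxolan-2-yl]benzene-1,2-diol | COc1cc([C@H](O[Si](C)(C)C(C)(C)C)[C@H]2CO[C@H](c3ccc(O)c(O)c3)[C@H]2CO[Si](C)(C)C(C)(C)C)ccc1O
A1 | alternative 1 | (3S,4R)-4-{(S)-[3,4-bis(benzyloxy)phenyl][(tert-butyldimethylsilyl)oxy]methyl}-3-{[4-(benzyloxy)-3-methoxyphenyl](hydroxy)methyl}oxolan-2-one (C7 epimers) | COc1cc(C(O)[C@H]2C(=O)OC[C@@H]2[C@H](O[Si](C)(C)C(C)(C)C)c2ccc(OCc3ccccc3)c(OCc3ccccc3)c2)ccc1OCc1ccccc1
A2 | alternative 2 | 2-{(R)-[3,4-bis(benzyloxy)phenyl]({(2E)-3-[4-(benzyloxy)-3-methoxyphenyl]prop-2-en-1-yl}oxy)methyl}oxirane (epoxide epimers) | COc1cc(/C=C/CO[C@@H](C2CO2)c2ccc(OCc3ccccc3)c(OCc3ccccc3)c2)ccc1OCc1ccccc1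
A3 | alternative 3 | (4R,5R)-5-[4-(benzyloxy)-3-methoxyphenyl]-4-({[3,4-bis(benzyloxy)phenyl]methoxy}methyl)-3-diazooxolan-2-one | [N-]=[N+]=C1C(=O)O[C@@H](c2ccc(OCc3ccccc3)c(OC)c2)[C@H]1COCc1ccc(OCc2ccccc2)c(OCc2ccccc2)c1
A4 | alternative 3 | (3R,3aR,6R,6aS)-3-[4-(benzyloxy)-3-methoxyphenyl]-6-[3,4-bis(benzyloxy)phenyl]tetrahydro-1H,3H-furo[3,4-c]furan-1-one | COc1cc([C@H](O3)[C@H]2CO[C@@H](c4ccc(OCc5ccccc5)c(OCc5ccccc5)c4)[C@H]2C3=O)ccc1OCc1ccccc1
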